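## Retrosynthetic overview

1. The 1,2-dioxane (the only ring) is closed last: the O–C3 bond is formed by a catalyst-controlled 6-exo-trig peroxy-Michael addition of the C6 hydroperoxide onto an (E)-2-methyl enoate, fixing C3 and C2.
2. C6–OOH and C14–OOH are made together from a (6S,14S) ditertiary diol by double invertive perhydrolysis through its phosphinites.
3. The enoate comes from Wittig olefination of a γ-lactol, which is carried as its methyl acetal through the C–C couplings.
4. C8–C9 is made by alkyl–alkyl Suzuki coupling and C11–C12 by Grignard opening of an oxetane; (R)-1-bromo-3-chloro-2-methylpropane supplies C9–C11 and the C10 centre.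
5. The vinyl acetal and the oxetane both come from (R)-linalool, which fits both C6 and C14 because each is inverted later.

Assumptions: carbons are numbered C1–C18 along the target chain (C1 ester carbon, C3 and C6 ring carbons, C10 methine, C14 hydroperoxy carbon); commercial (R)-(−)-linalool and (R)-1-bromo-3-chloro-2-methylpropane are taken as enantiopure; catalyst Q is the (S)-tert-leucine-derived one, and its mirror image is used if the sense of induction proves opposite.

Catalyst Q is N-[3,5-bis(trifluoromethyl)phenyl]-N′-[(2S)-3,3-dimethyl-1-{[tris(4-methoxyphenyl)-λ5-phosphanylidene]amino}butan-2-yl]urea, SMILES COc1ccc(cc1)P(=NC[C@@H](NC(=O)Nc1cc(cc(c1)C(F)(F)F)C(F)(F)F)C(C)(C)C)(c1ccc(OC)cc1)c1ccc(OC)cc1. A urea rather than a thiourea is chosen so that no sulfur is exposed to the hydroperoxide.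

## Route

Step 1
Reactants: 1 (R)-(−)-linalool, (3R)-3,7-dimethylocta-1,6-dien-3-ol
Product: 3 (3R)-3,7-dimethyloct-6-ene-1,3-diol, via alkyl-9-BBN adduct 2 (not isolated)
Conditions: 9-BBN (1.2 equiv), THF, 0 °C to rt; then aq. NaOH, 30% H2O2, 0 °C
Reagents that add atoms: hydrogen peroxide, OO
Why: Chemoselective anti-Markovnikov hydroboration–oxidation: 9-BBN adds to the monosubstituted vinyl group far faster than to the trisubstituted alkene, and the carbinol centre is not touched.

Step 2
Reactants: 3 (3R)-3,7-dimethyloct-6-ene-1,3-diol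
Product: 5 (2R)-2-methyl-2-(4-methylpent-3-en-1-yl)oxetane, via monotosylate 4 (not isolated)
Conditions: n-BuLi (1.0 equiv), THF, 0 °C; TsCl (1.0 equiv); then n-BuLi (1.0 equiv), 60 °C
Reagents that add atoms: none
Why: One-pot intramolecular Williamson etherification (4-exo-tet): the primary alkoxide is tosylated selectively and the tertiary alkoxide then displaces the tosylate, so the C–O bond at the stereocentre is never broken (retention).

Step 3
Reactants: 1 (R)-(−)-linalool
Product: 7 (5R)-5-ethenyl-2-methoxy-5-methyloxolane (both anomers), via lactol 6 (not isolated)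
Conditions: O3 (1.0 equiv, Sudan Red 7B end point), CH2Cl2/MeOH, −78 °C; Me2S; then PPTS (cat.), MeOH, rt
Reagents that add atoms: methanol, CO
Why: Chemoselective ozonolysis (the electron-rich trisubstituted alkene reacts much faster than the vinyl group) followed by acid-catalysed acetalisation of the resulting γ-lactol, which masks the C3 aldehyde and the C6 oxygen in one ring; the quaternary centre is untouched.

Step 4
Reactants: 7 (5R)-5-ethenyl-2-methoxy-5-methyloxolane; 8 (R)-1-bromo-3-chloro-2-methylpropane
Product: 10 (2S)-2-[(4S)-5-chloro-4-methylpentyl]-5-methoxy-2-methyloxolane, via alkyl-9-BBN adduct 9 (not isolated)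
Conditions: 9-BBN, THF, rt; then 8 (1.5 equiv), NiCl2·glyme (6 mol%), trans-N,N′-dimethylcyclohexane-1,2-diamine (8 mol%), KOt-Bu, i-BuOH, dioxane, rt
Reagents that add atoms: none
Why: Hydroboration then nickel-catalysed alkyl–alkyl Suzuki–Miyaura coupling: halogen abstraction by nickel is little affected by the β-branch and takes C–Br over C–Cl, forming C8–C9; C10 is carried in from 8 unchanged.

Step 5
Reactants: 10 (2S)-2-[(4S)-5-chloro-4-methylpentyl]-5-methoxy-2-methyloxolane; 5 (2R)-2-methyl-2-(4-methylpent-3-en-1-yl)oxetane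
Product: 12 (6S,10R)-13-[(2S)-5-methoxy-2-methyloxolan-2-yl]-2,6,10-trimethyltridec-2-en-6-ol, via Grignard reagent 11 (not isolated)
Conditions: Mg, THF, reflux; then 5 (1.2 equiv), CuBr·SMe2 (10 mol%), THF, −20 °C to rt; H2O
Reagents that add atoms: none
Why: Grignard formation and copper-catalysed SN2 opening of the oxetane at its unsubstituted CH2 form C11–C12 and release the C14 tertiary alcohol with the configuration of 5 retained.

Step 6
Reactants: 12 (6S,10R)-13-[(2S)-5-methoxy-2-methyloxolan-2-yl]-2,6,10-trimethyltridec-2-en-6-ol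
Product: 13 (5S)-5-[(4R,8S)-8-hydroxy-4,8,12-trimethyltridec-11-en-1-yl]-5-methyloxolan-2-ol (both anomers)
Conditions: AcOH/THF/H2O (3:1:1), 40 °C
Reagents that add atoms: water, O
Why: Acid hydrolysis of the furanoside-type mixed acetal is fast under conditions that leave the tertiary alcohol and the trisubstituted alkene alone.

Step 7
Reactants: 13 (5S)-5-[(4R,8S)-8-hydroxy-4,8,12-trimethyltridec-11-en-1-yl]-5-methyloxolan-2-ol; 14 methyl 2-(triphenyl-λ5-phosphanylidene)propanoate
Product: 15 methyl (2E,6S,10R,14S)-6,14-dihydroxy-2,6,10,14,18-pentamethylnonadeca-2,17-dienoate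
Conditions: toluene, 90 °C
Reagents that add atoms: none
Why: Wittig olefination of the open hydroxy-aldehyde form of the lactol with a stabilised α-methyl ylide gives the (E)-enoate (typically >95:5) and frees the C6 tertiary hydroxyl.

Step 8
Reactants: 15 methyl (2E,6S,10R,14S)-6,14-dihydroxy-2,6,10,14,18-pentamethylnonadeca-2,17-dienoate
Product: 18 methyl (2E,6R,10R,14R)-6,14-dihydroperoxy-2,6,10,14,18-pentamethylnonadeca-2,17-dienoate, via bis-phosphinite 16 (not isolated), via bis-phosphonium phenoxide 17 (not isolated)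
Conditions: Ph2PCl, Et3N, DMAP (cat.), THF, 0 °C to rt, filter under Ar; 2,6-dimethyl-1,4-benzoquinone, CH2Cl2, 0 °C; then anhydrous H2O2 in Et2O (excess), 0 °C
Reagents that add atoms: hydrogen peroxide, OO
Why: Proposed new method: oxidation–reduction condensation with H2O2 as the acidic partner — each tert-alkyl phosphinite adds to the quinone to give an alkoxy(aryloxy)phosphonium phenoxide (17), H2O2 (pKa about 11.6) protonates the phenoxide, and the α-effect nucleophile HOO− attacks the tertiary carbon from the rear within the ion pair while the phosphinate leaves, so C6 and C14 are each set by inversion (6S,14S to 6R,14R), and preforming 17 keeps trivalent phosphorus away from the peroxide; the closest known reactions are the same quinone-mediated condensation of chiral tert-alkyl phosphinites with carboxylic acids, phenols and thiols (inversion at tertiary carbon) and the Lewis-acid opening of 2,2-disubstituted oxetanes by H2O2 (inversion at tertiary carbon).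

Step 9
Reactants: 18 methyl (2E,6R,10R,14R)-6,14-dihydroperoxy-2,6,10,14,18-pentamethylnonadeca-2,17-dienoate
Product: 19 methyl (2R)-2-[(3S,6R)-6-[(4R,8R)-8-hydroperoxy-4,8,12-trimethyltridec-11-en-1-yl]-6-methyl-1,2-dioxan-3-yl]propanoate
Conditions: catalyst Q (10 mol%), toluene, −20 °C
Reagents that add atoms: none
Why: Proposed new method: enantioface-selective intramolecular peroxy-Michael addition under bifunctional iminophosphorane catalysis — the superbasic P=N deprotonates the C6 hydroperoxide (pKa about 13), the urea binds the ester carbonyl, the ion pair closes 6-exo-trig through a chair on the C3 face chosen by the catalyst (the two C6 substituents are too alike to bias it), and the urea-bound enolate is protonated at C2 by the aminophosphonium N–H in the same pocket, setting C3 (S) and C2 (R) while C6, C10 and C14 are untouched; the closest known reactions are iminophosphorane-catalysed enantioselective intramolecular oxa-Michael additions of alcohols to α,β-unsaturated esters, the related sulfa-Michael/protonation of α-substituted acrylates, and unselective amine-promoted peroxy-Michael closures of hydroperoxy enoates.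

## Compound list

1 | (R)-(−)-linalool, (3R)-3,7-dimethylocta-1,6-dien-3-ol | C=C[C@](C)(O)CCC=C(C)C | starting material
2 | 9-[(3S)-3-hydroxy-3,7-dimethyloct-6-en-1-yl]-9-borabicyclo[3.3.1]nonane (same spatial arrangement as 1) | C1CC2CCCC(C1)B2CC[C@](C)(O)CCC=C(C)C | intermediate
3 | (3R)-3,7-dimethyloct-6-ene-1,3-diol | OCC[C@](C)(O)CCC=C(C)C | intermediate
4 | (3R)-3-hydroxy-3,7-dimethyloct-6-en-1-yl 4-methylbenzenesulfonate | Cc1ccc(cc1)S(=O)(=O)OCC[C@](C)(O)CCC=C(C)C | intermediate
5 | (2R)-2-methyl-2-(4-methylpent-3-en-1-yl)oxetane | C1C[C@](C)(O1)CCC=C(C)C | intermediate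
6 | (5R)-5-ethenyl-5-methyloxolan-2-ol (both anomers) | C=C[C@]1(C)OC(O)CC1 | intermediate
7 | (5R)-5-ethenyl-2-methoxy-5-methyloxolane (both anomers) | C=C[C@]1(C)OC(OC)CC1 | intermediate
8 | (R)-1-bromo-3-chloro-2-methylpropane | BrC[C@H](C)CCl | starting material
9 | 9-{2-[(2S)-5-methoxy-2-methyloxolan-2-yl]ethyl}-9-borabicyclo[3.3.1]nonane | COC1CC[C@](C)(CCB2C3CCCC2CCC3)O1 | intermediate
10 | (2S)-2-[(4S)-5-chloro-4-methylpentyl]-5-methoxy-2-methyloxolane | COC1CC[C@](C)(CCC[C@H](C)CCl)O1 | intermediate
11 | chlorido{(2S)-5-[(2S)-5-methoxy-2-methyloxolan-2-yl]-2-methylpentyl}magnesium | COC1CC[C@](C)(CCC[C@H](C)C[Mg]Cl)O1 | intermediate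
12 | (6S,10R)-13-[(2S)-5-methoxy-2-methyloxolan-2-yl]-2,6,10-trimethyltridec-2-en-6-ol | COC1CC[C@](C)(CCC[C@H](C)CCC[C@@](C)(CCC=C(C)C)O)O1 | intermediate
13 | (5S)-5-[(4R,8S)-8-hydroxy-4,8,12-trimethyltridec-11-en-1-yl]-5-methyloxolan-2-ol (both anomers) | OC1CC[C@](C)(CCC[C@H](C)CCC[C@@](C)(CCC=C(C)C)O)O1 | intermediate
14 | methyl 2-(triphenyl-λ5-phosphanylidene)propanoate | COC(=O)C(C)=P(c1ccccc1)(c1ccccc1)c1ccccc1 | starting material
15 | methyl (2E,6S,10R,14S)-6,14-dihydroxy-2,6,10,14,18-pentamethylnonadeca-2,17-dienoate | COC(=O)/C(C)=C/CC[C@@](C)(O)CCC[C@H](C)CCC[C@](C)(O)CCC=C(C)C | intermediate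
16 | 15 with both tertiary hydroxyls as diphenylphosphinites (O–PPh2) | COC(=O)/C(C)=C/CC[C@@](C)(OP(c1ccccc1)c1ccccc1)CCC[C@H](C)CCC[C@](C)(OP(c1ccccc1)c1ccccc1)CCC=C(C)C | intermediate
17 | 16 with each phosphorus bound to the quinone oxygen as a diphenyl(4-oxido-3,5-dimethylphenoxy)phosphonium zwitterion | COC(=O)/C(C)=C/CC[C@@](C)(O[P+](c1ccccc1)(c1ccccc1)Oc1cc(C)c([O-])c(C)c1)CCC[C@H](C)CCC[C@](C)(O[P+](c1ccccc1)(c1ccccc1)Oc1cc(C)c([O-])c(C)c1)CCC=C(C)C | intermediate
18 | methyl (2E,6R,10R,14R)-6,14-dihydroperoxy-2,6,10,14,18-pentamethylnonadeca-2,17-dienoate | COC(=O)/C(C)=C/CC[C@](C)(OO)CCC[C@H](C)CCC[C@@](C)(OO)CCC=C(C)C | intermediate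
19 | methyl (2R)-2-[(3S,6R)-6-[(4R,8R)-8-hydroperoxy-4,8,12-trimethyltridec-11-en-1-yl]-6-methyl-1,2-dioxan-3-yl]propanoate | COC(=O)[C@H](C)[C@@H]1CC[C@@](C)(CCC[C@H](C)CCC[C@](C)(CCC=C(C)C)OO)OO1 | target

## Step count and risks

Total steps: 9. Longest linear sequence: 7 (steps 3, 4, 5, 6, 7, 8, 9 from (R)-linalool; the oxetane branch, steps 1, 2, 5–9, is equally long).

The three steps most likely to fail:

Step 8 (proposed new step). Hydroperoxide anion may attack phosphorus instead of carbon, the tertiary alkoxyphosphonium may eliminate, or inversion may be incomplete at one of the two centres. The fallback uses known chemistry and sets out from 15. Acid-catalysed perhydrolysis of the two tertiary alcohols (50% aq. H2O2, cat. H2SO4, THF, 0 °C, brief exposure) goes through the tertiary cations and gives methyl (2E,10R)-6,14-dihydroperoxy-2,6,10,14,18-pentamethylnonadeca-2,17-dienoate as the four C6/C14 stereoisomers F4. The (6R,14R) isomer is separated by preparative chiral-phase HPLC and comes back to the route at 18. This trades stereocontrol at C6 and C14 for a difficult separation and at best a quarter of the material.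

Step 9 (proposed new step). The α-methyl enoate is a weak acceptor, and the catalyst may control neither the C3 face nor the C2 protonation well; base-induced loss of the peroxide is a further risk. The fallback uses known chemistry, sets out from 18 and gives up catalyst control. Diethylamine in CF3CH2OH at rt, the established amine-promoted peroxy-Michael closure of hydroperoxy enoates, gives methyl 2-[(6R)-6-[(4R,8R)-8-hydroperoxy-4,8,12-trimethyltridec-11-en-1-yl]-6-methyl-1,2-dioxan-3-yl]propanoate as the four C2/C3 stereoisomers F5. The (2R,3S) isomer is isolated by preparative HPLC, which comes back to the route at 19.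

Step 4. The β-branched primary bromide may couple slowly, and the chloride may not stay fully untouched. The fallback sets out from 7 and reverses the polarity. Hydroboration–oxidation (9-BBN; NaOH, H2O2) gives 2-[(2R)-5-methoxy-2-methyloxolan-2-yl]ethan-1-ol F1. CBr4/PPh3 in CH2Cl2 at 0 °C gives (2R)-2-(2-bromoethyl)-5-methoxy-2-methyloxolane F2. Magnesium in THF gives bromido{2-[(2R)-5-methoxy-2-methyloxolan-2-yl]ethyl}magnesium F3. Copper-catalysed Grignard–alkyl bromide coupling with 8 (Li2CuCl4, 3 mol%, THF, −20 °C), which takes C–Br over C–Cl, comes back to the route at 10.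

## Further compounds

F1 | step 4 | 2-[(2R)-5-methoxy-2-methyloxolan-2-yl]ethan-1-ol | COC1CC[C@](C)(CCO)O1
F2 | step 4 | (2R)-2-(2-bromoethyl)-5-methoxy-2-methyloxolane | COC1CC[C@](C)(CCBr)O1
F3 | step 4 | bromido{2-[(2R)-5-methoxy-2-methyloxolan-2-yl]ethyl}magnesium | COC1CC[C@](C)(CC[Mg]Br)O1
F4 | step 8 | methyl (2E,10R)-6,14-dihydroperoxy-2,6,10,14,18-pentamethylnonadeca-2,17-dienoate, four C6/C14 stereoisomers | COC(=O)/C(C)=C/CCC(C)(OO)CCC[C@H](C)CCCC(C)(OO)CCC=C(C)C
F5 | step 9 | methyl 2-[(6R)-6-[(4R,8R)-8-hydroperoxy-4,8,12-trimethyltridec-11-en-1-yl]-6-methyl-1,2-dioxan-3-yl]propanoate, four C2/C3 stereoisomers | COC(=O)C(C)C1CC[C@@](C)(CCC[C@H](C)CCC[C@](C)(CCC=C(C)C)OO)OO1
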